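**Retrosynthetic overview**
1. Quinone ⇒ 3-heptadecyl-5-methoxyphenol. The last oxygen goes in para to the phenol OH after the ring exists, as in the plant pathway to alkylresorcinol-derived quinones.
2. Phenol ⇒ linear stearoyl-primed tetraketide acid, by C2–C7 aldol, dehydration and loss of the C1 carboxyl as CO2 (the alkylresorcinol synthase sequence). The C3 oxygen already carries its methyl group as an enol ether, so no resorcinol has to be desymmetrised later.
3. Tetraketide acid ⇒ its stable lactone form, 4-methoxy-6-(2-oxononadecyl)-2-pyrone, opened by hydroxide in the same flask as the cyclisation.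
4. Ketopyrone ⇒ stearoyl chloride (starter unit) plus triacetic acid lactone methyl ether (all three extender units in one purchased piece), joined by one C–C bond.
5. Ring order: the pyrone ring is bought and consumed. The only ring formed is the six-membered carbocycle (step 2), which is oxidised to the quinone in step 3.

Assumption: the target has no stereocentre and no stereogenic double bond, so it is achiral and needs no stereocontrol; 4-methoxy-6-methyl-2-pyrone is taken as a catalogue compound.

**Step 1**
Reactants: 1 triacetic acid lactone methyl ether (4-methoxy-6-methyl-2H-pyran-2-one); 2 stearoyl chloride (octadecanoyl chloride)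
Product: 4 ketopyrone 4-methoxy-6-(2-oxononadecyl)-2H-pyran-2-one, via lithiated pyrone 3 (not isolated)
Conditions: 1 (2.1 equiv), LiN(iPr)2 (2.1 equiv), THF, −78 °C, 1 h; then 2 (1.0 equiv), −78 → −30 °C; aq HCl (1 mol/L) quench; surplus 1 recovered
Reagents that add atoms: none
Why: Vinylogous Claisen-type C-acylation, in which the amide base removes the conjugated C6-methyl proton of 1, the extended enolate 3 attacks the acid chloride through carbon at −78 °C, and the second equivalent of 3 at once deprotonates the far more acidic product 4 and so shields it from double acylation; no stereocentre is formed.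

**Step 2**
Reactants: 4 ketopyrone 4-methoxy-6-(2-oxononadecyl)-2H-pyran-2-one
Product: 7 alkylresorcinol monomethyl ether (3-heptadecyl-5-methoxyphenol), via ring-opened tetraketide acid 5 (not isolated), via methoxy-resorcylic acid 6 (not isolated)
Conditions: KOH (6 equiv, 2 mol/L aq), 1,4-dioxane, N2, 23 → 50 °C, 16 h; then aq HCl (6 mol/L) to pH 1, reflux, 3 h
Reagents that add atoms: none
Why: Proposed new method: hydroxide opens the lactone carbonyl of 4 to the carboxylate of 5, which cannot enter the competing Claisen (acylphloroglucinol) closure, so C2, pushed by both the enol-ether oxygen and the C5 dienolate, adds to the C7 ketone (6-enolexo aldol), E1cB loss of water and enolisation give 6 irreversibly with the methyl ether intact, and hot acid then protonates the carboxyl-bearing carbon (para to OH, ortho to OMe) and expels CO2; the closest known reaction type is the base-induced biomimetic conversion of 6-(2-oxoalkyl)-4-hydroxy-2-pyrones such as tetraacetic lactone into orsellinic-type acids, joined to the easy protodecarboxylation of 2,4-dioxygenated 6-alkylbenzoic acids, and no stereocentre is formed.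

**Step 3**
Reactants: 7 alkylresorcinol monomethyl ether (3-heptadecyl-5-methoxyphenol)
Product: 8 2-heptadecyl-6-methoxy-1,4-benzoquinone (target)
Conditions: (KSO3)2NO (2.5 equiv), KH2PO4 (aq buffer), acetone–THF–H2O, 23 °C, 2 h
Reagents that add atoms: potassium nitrosodisulfonate (Fremy's salt), [K+].[K+].[O-]S(=O)(=O)N([O])S(=O)(=O)[O-]
Why: Teuber oxidation, in which one nitroxyl radical abstracts the phenolic hydrogen, a second couples at the free para carbon between OMe and the alkyl chain, and loss of imidodisulfonate gives the para-quinone, as known for lower homologues such as primin; no stereocentre is formed.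

**Compound list**
1 | 4-methoxy-6-methyl-2H-pyran-2-one | CC1=CC(OC)=CC(=O)O1 | starting material
2 | stearoyl chloride | CCCCCCCCCCCCCCCCCC(=O)Cl | starting material
3 | lithium salt of the C6-methyl anion of 1 | [Li+].[CH2-]C1=CC(OC)=CC(=O)O1 | intermediate
4 | 4-methoxy-6-(2-oxononadecyl)-2H-pyran-2-one | CCCCCCCCCCCCCCCCCC(=O)CC1=CC(OC)=CC(=O)O1 | intermediate
5 | (2E)-3-methoxy-5,7-dioxotetracos-2-enoic acid (potassium salt in the flask) | CCCCCCCCCCCCCCCCCC(=O)CC(=O)C/C(OC)=C\C(=O)O | intermediate
6 | 6-heptadecyl-4-hydroxy-2-methoxybenzoic acid | CCCCCCCCCCCCCCCCCc1cc(O)cc(OC)c1C(=O)O | intermediate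
7 | 3-heptadecyl-5-methoxyphenol | CCCCCCCCCCCCCCCCCc1cc(O)cc(OC)c1 | intermediate
8 | 2-heptadecyl-6-methoxycyclohexa-2,5-diene-1,4-dione | CCCCCCCCCCCCCCCCCC1=CC(=O)C=C(OC)C1=O | target

Total step count: 3. Longest linear sequence: 3.

**Steps most likely to fail**

Step 2 carries the highest risk. Hydroxide may displace the enol-ether methoxy group, cleave the 5,7-diketone by retro-Claisen reaction, or let 5 close back to pyrones faster than the aldol runs.
- The fallback gives up the pyrone mask, cyclises the free tetraketide ester under mild base, and moves the O-methylation after ring formation. It sets out from 2 and comes back at 7.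
- Methanolysis of 2 gives methyl stearate F1.
- The trianion of commercial methyl 3,5-dioxohexanoate (LiN(iPr)2, 3.3 equiv, THF, 0 °C) is acylated at its terminal carbon by F1 to give methyl 3,5,7-trioxotetracosanoate F2.
- In a KHCO3–K2CO3 buffer of pH 9–10 with THF at 23 °C, F2 closes by the C2–C7 aldol to methyl 6-heptadecyl-2,4-dihydroxybenzoate F3.
- MeI (1.05 equiv) and K2CO3 in acetone methylate only the non-chelated 4-OH, giving methyl 6-heptadecyl-2-hydroxy-4-methoxybenzoate F4.
- KOH in aqueous ethylene glycol at 120 °C saponifies the hindered ester to 6-heptadecyl-2-hydroxy-4-methoxybenzoic acid F5. This loses CO2 on acidification and heating and gives 7.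

Step 1 is next. O-acylation or double acylation may occur, 3 may self-condense with 1, or 2 may form a ketene.
- The fallback replaces the acylation by an aldol addition followed by oxidation. It sets out from 1 and comes back at 4.
- Compound 1 is lithiated to 3 (1.1 equiv LiN(iPr)2, THF, −78 °C) and added to commercial octadecanal. This is the well-behaved reaction of this anion.
- The product is 6-(2-hydroxynonadecyl)-4-methoxy-2H-pyran-2-one F6, racemic. Its carbinol centre is erased at once by Dess–Martin periodinane in CH2Cl2 at 23 °C, which gives 4.

Step 3 is the least risky. The C17 phenol dissolves poorly in the aqueous medium, and ortho-quinone or coupling products may form.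
- The fallback lets the carboxyl group fix the site of oxygenation, instead of relying on the selectivity of a radical coupling. It sets out from 6 and comes back at 8.
- Step 2 is stopped after cold acidification (0 °C, pH 3) and 6 is isolated.
- PhI(OAc)2 (2.2 equiv) in MeCN–H2O at 0 °C makes water attack the carboxyl-bearing carbon para to the phenol OH.
- Loss of CO2 gives 2-heptadecyl-6-methoxybenzene-1,4-diol F7, which the second equivalent of oxidant takes to 8.

**Further compounds**
F1 | step 2 | methyl stearate | CCCCCCCCCCCCCCCCCC(=O)OC
F2 | step 2 | methyl 3,5,7-trioxotetracosanoate | CCCCCCCCCCCCCCCCCC(=O)CC(=O)CC(=O)CC(=O)OC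
F3 | step 2 | methyl 6-heptadecyl-2,4-dihydroxybenzoate | CCCCCCCCCCCCCCCCCc1cc(O)cc(O)c1C(=O)OC
F4 | step 2 | methyl 6-heptadecyl-2-hydroxy-4-methoxybenzoate | CCCCCCCCCCCCCCCCCc1cc(OC)cc(O)c1C(=O)OC
F5 | step 2 | 6-heptadecyl-2-hydroxy-4-methoxybenzoic acid | CCCCCCCCCCCCCCCCCc1cc(OC)cc(O)c1C(=O)O
F6 | step 1 | 6-(2-hydroxynonadecyl)-4-methoxy-2H-pyran-2-one (racemic) | CCCCCCCCCCCCCCCCCC(O)CC1=CC(OC)=CC(=O)O1
F7 | step 3 | 2-heptadecyl-6-methoxybenzene-1,4-diol | CCCCCCCCCCCCCCCCCc1cc(O)cc(OC)c1O
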